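The numbers in the tables are calculated for substances that don't exist; noise was put on by code.

In this closed, stirred flask free catalyst turns starting material into product, and the ratio I begin from is one of two shares: at 70 min the reading of the grey run comes to 29.6 % of its starting material and that of the ochre run to 19.4 %, which is 1.53 to one, while their charges of free catalyst stand at 1.50 to one.

| setting | red | blue | grey | ochre | teal |
|---|---|---|---|---|---|
| starting material | 0.0800 M | 0.0400 M | 0.0800 M | 0.120 M | 0.200 M |
| free catalyst | 4.00 × 10⁻⁴ M | 4.00 × 10⁻⁴ M | 6.00 × 10⁻⁴ M | 4.00 × 10⁻⁴ M | 4.00 × 10⁻⁴ M |
| time |  |  |  |  | 70 min |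

| run | time / min | [product] / M |
|---|---|---|
| red run | 2.8 | 0.0037 |
| red run | 4.4 | 0.0049 |
| red run | 7.0 | 0.0057 |
| red run | 11 | 0.0079 |
| red run | 18 | 0.0105 |
| red run | 28 | 0.0132 |
| red run | 44 | 0.0161 |
| red run | 70 | 0.0147 |
| blue run | 2.8 | 0.0029 |
| blue run | 4.4 | 5 × 10⁻⁴ |
| blue run | 7.0 | 0.0014 |
| blue run | 11 | 0.0033 |
| blue run | 18 | 0.0049 |
| blue run | 28 | 0.0050 |
| blue run | 44 | 0.0075 |
| blue run | 70 | 0.0073 |
| grey run | 2.8 | 0.0045 |
| grey run | 4.4 | 0.0052 |
| grey run | 7.0 | 0.0091 |
| grey run | 11 | 0.0113 |
| grey run | 18 | 0.0158 |
| grey run | 28 | 0.0189 |
| grey run | 44 | 0.0223 |
| grey run | 70 | 0.0237 |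
| ochre run | 2.8 | 0.0051 |
| ochre run | 4.4 | 0.0068 |
| ochre run | 7.0 | 0.0075 |
| ochre run | 11 | 0.0110 |
| ochre run | 18 | 0.0161 |
| ochre run | 28 | 0.0185 |
| ochre run | 44 | 0.0220 |
| ochre run | 70 | 0.0233 |

(standard deviation of a reading: 0.001 M)

- Overall: starting material -> product, with free catalyst as catalyst.
- Constant volume, constant temperature.
- Bound and free are read together.
- An order is taken over about fifteen percent of the charge, up and down.

* apparent order in [free catalyst] of the starting rate, round the charge of the red run (the rate where two percent of its starting material have turned into product)
* apparent order in [starting material] of the starting rate, round the charge of the red run (the rate where two percent of its starting material have turned into product) (one fixed amount of product, the same in the runs compared)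
* product in the teal run at 70 min, as a share of the starting material charged

So I divide, and the ochre run gives 485 /M; I call this share turned at 70 min per unit of free catalyst charged the catalyst capacity, which is a turnover number taken per unit of starting material charged. The blue run, on the same c(free catalyst) as the ochre run, reads 18.2 %, and one reading there carries a scatter of 2.50 % of its charge, so within that scatter I read the capacity as unchanged between these two charges. Multiplying by the catalyst charge of the teal run, I reckon a share of 19.4 %, or 0.0388 M of product. The weak link is plain: the teal charge is 1.67 times the ochre charge, higher than the charge of any earlier run, so I have no reading of the capacity up there.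

For the orders I take the readings at 18 min, a fixed time and not a fixed amount of product, so what I get is my own rough stand-in for the orders of the starting rate. The product read in the grey run against the red run gives 1.01 in catalyst, and the ochre run against the red run gives 1.05 in starting material.

The forecast says 1.15 in catalyst and 1.15 in starting material, both higher than mine, and 19 % for the teal run, with the words “Teal should reach about 19%, perhaps slightly less if saturation begins”.

The flask gives 1.1 in catalyst, 1.5 in starting material, and 15.3 % for the teal run. Where two percent of the red charge has turned into product, the ochre run goes 1.8 times as fast as the red run, which is more than the ratio of 1.50 between their charges of starting material.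

    free catalyst + starting material ⇌ catalyst-substrate complex, settled at all times (1.290 /M)
    catalyst-substrate complex + starting material ⇌ doubly bound catalyst, settled at all times (5.390 /M)
    doubly bound catalyst → product + catalyst-substrate complex (188.4 /min)
    2 starting material ⇌ idle substrate dimer, settled at all times (7.820 /M)
    free catalyst + starting material → spent catalyst + starting material (1.386 /M/min)

Reforged, the capacity of the teal run is 383 /M, lower than the 485 /M of the ochre run, while the 70 min reading of the grey run gives 494 /M.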